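**Plan**

- Retrosynthesis: the three phenolic O–H bonds are masked as MOM ethers and the C2–H/C3–H pair is removed (flavanone to flavone). Ring B is then cut at C2'–C3' and C1'–C6'. The chromone is cut at the alkyne carbon C2' (one-carbon homologation of a C2 aldehyde), at O1–C2 and C2–C3 (2-hydroxyacetophenone plus diethyl oxalate), and at the two ring A C–prenyl bonds.
- Enabling feature: ring B carries C3'–OH, C4'–OMe and C5'–prenyl on three neighbouring carbons, with hydrogen at C2' and C6'. The C3' oxygen with C3', C4', C5' and C6' are the five ring atoms of 3-methoxy-4-prenylfuran, and C1'–C2' is an alkyne on C2 of the chromone.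
- Forward order: ring A is prenylated and protected, ring C is closed as a chromone-2-carboxylate and its ester is turned into an ethynyl group. The furan is made separately from 3,4-dibromofuran, and ring B is closed on the alkyne by cycloaddition and bridge opening.
- Stereochemistry: the only stereocentre, C2 (S), is set in the penultimate step by ligand-controlled CuH conjugate reduction of the flavone C2=C3 bond. Mild acid then frees the phenols.

Key step: step 9

Assumption: (S)-DTBM-SEGPHOS is taken to deliver hydride to the C2 face that gives the (2S)-flavanone, by analogy with CuH reductions of 3-substituted cyclic enones; if a test reduction shows the opposite sense, the (R)-ligand is used and nothing else changes. "Prenyl" means 3-methylbut-2-enyl throughout.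

**Route**

Step 1
Reactants: 1 2,4,6-trihydroxyacetophenone; 2 prenyl bromide (1-bromo-3-methylbut-2-ene)
Product: 3 1-[2,4,6-trihydroxy-3,5-bis(3-methylbut-2-enyl)phenyl]ethanone
Conditions: 2 (2.2 equiv), 10% aq KOH, 0 °C to rt
Reagents that add atoms: none
Why: Friedel–Crafts-type C-alkylation of the phloroglucinol phenoxide, in which the two free ring carbons are the only nucleophilic carbon sites, is the standard entry to 3,5-diprenylphloroacetophenones, with O-alkylated and over-alkylated material removed by chromatography.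

Step 2
Reactants: 3 1-[2,4,6-trihydroxy-3,5-bis(3-methylbut-2-enyl)phenyl]ethanone
Product: 4 1-[2-hydroxy-4,6-bis(methoxymethoxy)-3,5-bis(3-methylbut-2-enyl)phenyl]ethanone
Conditions: MOMCl (2.3 equiv), i-Pr2NEt, CH2Cl2, 0 °C to rt
Reagents that add atoms: chloromethyl methyl ether, COCCl
Why: Williamson-type O-alkylation (MOM protection) should cap the 4-hydroxyl and one ortho hydroxyl, while the other ortho hydroxyl stays free because it is hydrogen-bonded to the acetyl carbonyl and is kept as the future ring oxygen.

Step 3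
Reactants: 4 1-[2-hydroxy-4,6-bis(methoxymethoxy)-3,5-bis(3-methylbut-2-enyl)phenyl]ethanone; 5 diethyl oxalate
Product: 7 ethyl 5,7-bis(methoxymethoxy)-6,8-bis(3-methylbut-2-enyl)-4-oxo-4H-chromene-2-carboxylate, via diketo ester 6 (not isolated)
Conditions: NaOEt, EtOH–THF, 60 °C; then AcOH, 70 °C
Reagents that add atoms: none
Why: Claisen condensation of the methyl ketone enolate with the oxalate followed by cyclodehydration closes ring C, since the free phenol adds to the very electrophilic α-keto ester carbonyl and the hemiketal loses water in warm acetic acid, a medium mild enough for the MOM ethers and for prenyl groups that have no free ortho hydroxyl.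

Step 4
Reactants: 7 ethyl 5,7-bis(methoxymethoxy)-6,8-bis(3-methylbut-2-enyl)-4-oxo-4H-chromene-2-carboxylate
Product: 8 2-(hydroxymethyl)-5,7-bis(methoxymethoxy)-6,8-bis(3-methylbut-2-enyl)chromen-4-one
Conditions: NaBH4, MeOH–THF, 0 °C
Reagents that add atoms: none
Why: chemoselective borohydride reduction should take only the ester, which is activated by the electron-poor, oxygen-bearing C2 of the pyranone, whereas the C4 carbonyl is a vinylogous ester and is inert at 0 °C.

Step 5
Reactants: 8 2-(hydroxymethyl)-5,7-bis(methoxymethoxy)-6,8-bis(3-methylbut-2-enyl)chromen-4-one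
Product: 9 5,7-bis(methoxymethoxy)-6,8-bis(3-methylbut-2-enyl)-4-oxo-4H-chromene-2-carbaldehyde
Conditions: Dess–Martin periodinane, CH2Cl2, rt
Reagents that add atoms: none
Why: Dess–Martin oxidation of a primary alcohol stops at the aldehyde and leaves trisubstituted alkenes and MOM acetals untouched.

Step 6
Reactants: 9 5,7-bis(methoxymethoxy)-6,8-bis(3-methylbut-2-enyl)-4-oxo-4H-chromene-2-carbaldehyde
Product: 10 2-ethynyl-5,7-bis(methoxymethoxy)-6,8-bis(3-methylbut-2-enyl)chromen-4-one
Conditions: dimethyl (1-diazo-2-oxopropyl)phosphonate, K2CO3, MeOH–THF, 0 °C to rt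
Reagents that add atoms: dimethyl (1-diazo-2-oxopropyl)phosphonate, CC(=O)C(=[N+]=[N-])P(=O)(OC)OC
Why: Seyferth–Gilbert homologation in the Ohira–Bestmann variant, in which the diazomethylphosphonate anion released by methanolysis olefinates the aldehyde and the alkylidene carbene rearranges by 1,2-hydrogen shift to the terminal alkyne under a carbonate base mild enough for the chromone.

Step 7
Reactants: 11 3,4-dibromofuran; 2 prenyl bromide (1-bromo-3-methylbut-2-ene)
Product: 13 3-bromo-4-(3-methylbut-2-enyl)furan, via 3-bromo-4-lithiofuran 12 (not isolated)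
Conditions: n-BuLi (1.0 equiv), THF, −78 °C; then CuBr·SMe2 (10 mol%), 2, −78 to −20 °C
Reagents that add atoms: none
Why: bromine–lithium exchange on one of the two equivalent C–Br bonds at −78 °C, where 3-furyllithiums keep their position, followed by copper-catalysed allylic substitution at the unhindered primary carbon of the bromide, should give the monoprenylated bromofuran.

Step 8
Reactants: 13 3-bromo-4-(3-methylbut-2-enyl)furan
Product: 14 3-methoxy-4-(3-methylbut-2-enyl)furan
Conditions: NaOMe, CuBr (10 mol%), MeOH–NMP, 110 °C, sealed tube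
Reagents that add atoms: sodium methoxide, [Na+].[O-]C
Why: Ullmann-type copper-catalysed C–O coupling of a 3-bromo five-membered heteroarene with methoxide is the usual entry to 3-methoxyfurans and 3-methoxythiophenes, and its basic, acid-free medium suits the acid-labile enol-ether furan.

Step 9
Reactants: 10 2-ethynyl-5,7-bis(methoxymethoxy)-6,8-bis(3-methylbut-2-enyl)chromen-4-one; 14 3-methoxy-4-(3-methylbut-2-enyl)furan
Product: 16 2-[3-hydroxy-4-methoxy-5-(3-methylbut-2-enyl)phenyl]-5,7-bis(methoxymethoxy)-6,8-bis(3-methylbut-2-enyl)chromen-4-one, via oxanorbornadiene cycloadduct 15 (not isolated)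
Conditions: 14 (3 equiv), toluene, 80 °C, sealed tube; then PPTS (10 mol%), CH2Cl2, rt
Reagents that add atoms: none
Why: Proposed new method: the furan 14, whose HOMO is raised by the 3-methoxy group and is largest at C2, should add in a normal-demand (4+2) cycloaddition across the alkyne of 10, whose terminal carbon is the electrophilic δ-position of the chromone vinylogous ynone, so that furan C2 bonds to the terminal alkyne carbon (the C3'–C2' bond) and furan C5 to the internal carbon (the C6'–C1' bond), as expected for a 2-alkoxydiene and a monoactivated dienophile. The closest known reaction type is the Diels–Alder reaction of 3-alkoxyfurans with acetylenic esters followed by acid isomerisation of the 7-oxanorbornadiene to a phenol; what is new is the weaker, doubly vinylogous activation of the dienophile, which is why heat and excess diene are used and why the reversible cycloaddition is drained by irreversible aromatisation. Ring B closes intermolecularly by concerted formation of both C–C bonds, and the acid then ionises the bridge C–O bond at the bridgehead next to the prenyl-bearing carbon, because only that cation is a methoxy-stabilised pentadienyl (vinylogous oxocarbenium) cation; loss of the proton from the other bridgehead leaves the former furan oxygen as the C3' hydroxyl. No stereocentre remains, since the two bridgehead centres of racemic 15 are destroyed on aromatisation. The step needs regioselectivity in the cycloaddition and in the bridge opening, both dictated by the furan methoxy group, and site selectivity for the alkyne, which is secured because the chromone C2=C3 bond is oxygen-substituted and part of the pyranone ring and the prenyl alkenes are unactivated.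

Step 10
Reactants: 16 2-[3-hydroxy-4-methoxy-5-(3-methylbut-2-enyl)phenyl]-5,7-bis(methoxymethoxy)-6,8-bis(3-methylbut-2-enyl)chromen-4-one
Product: 17 2-[4-methoxy-3-(methoxymethoxy)-5-(3-methylbut-2-enyl)phenyl]-5,7-bis(methoxymethoxy)-6,8-bis(3-methylbut-2-enyl)chromen-4-one
Conditions: MOMCl, i-Pr2NEt, CH2Cl2, 0 °C to rt
Reagents that add atoms: chloromethyl methyl ether, COCCl
Why: standard MOM protection (Williamson-type O-alkylation) removes the acidic O–H that would quench the CuH catalyst in step 11 and lets all three acetals be cleaved together at the end.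

Step 11
Reactants: 17 2-[4-methoxy-3-(methoxymethoxy)-5-(3-methylbut-2-enyl)phenyl]-5,7-bis(methoxymethoxy)-6,8-bis(3-methylbut-2-enyl)chromen-4-one
Product: 18 (2S)-2-[4-methoxy-3-(methoxymethoxy)-5-(3-methylbut-2-enyl)phenyl]-5,7-bis(methoxymethoxy)-6,8-bis(3-methylbut-2-enyl)-2,3-dihydrochromen-4-one
Conditions: Cu(OAc)2·H2O (5 mol%), (S)-DTBM-SEGPHOS (5.5 mol%), (EtO)2MeSiH, t-BuOH, toluene, 0 °C to rt
Reagents that add atoms: none
Why: CuH-catalysed asymmetric conjugate reduction (1,4-hydrosilylation), a reaction type known for 2-substituted chromones and β,β-disubstituted cyclic enones, should deliver hydride to C2 on the face chosen by the chiral bisphosphine and so set C2 as S, while tert-butanol protonates the copper enolate before it can open the ring and the isolated trisubstituted alkenes and the electron-rich, doubly ortho-substituted C4 ketone are not reduced.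

Step 12
Reactants: 18 (2S)-2-[4-methoxy-3-(methoxymethoxy)-5-(3-methylbut-2-enyl)phenyl]-5,7-bis(methoxymethoxy)-6,8-bis(3-methylbut-2-enyl)-2,3-dihydrochromen-4-one
Product: 19 isoamoritin
Conditions: 3 M aq HCl, MeOH, 40 °C
Reagents that add atoms: none
Why: acid-catalysed acetal cleavage (transacetalisation to dimethoxymethane) frees the three phenols under conditions routinely used on prenylated flavanones, mild enough to avoid chroman formation from the ortho-prenylphenols and ring-opening racemisation at C2, and ring A is symmetric so no Wessely–Moser isomer can arise.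

**Compound list**

1 | 2,4,6-trihydroxyacetophenone | CC(=O)c1c(O)cc(O)cc1O | starting material
2 | prenyl bromide (1-bromo-3-methylbut-2-ene) | CC(C)=CCBr | starting material
3 | 1-[2,4,6-trihydroxy-3,5-bis(3-methylbut-2-enyl)phenyl]ethanone | CC(=O)c1c(O)c(CC=C(C)C)c(O)c(CC=C(C)C)c1O | intermediate
4 | 1-[2-hydroxy-4,6-bis(methoxymethoxy)-3,5-bis(3-methylbut-2-enyl)phenyl]ethanone | CC(=O)c1c(O)c(CC=C(C)C)c(OCOC)c(CC=C(C)C)c1OCOC | intermediate
5 | diethyl oxalate | CCOC(=O)C(=O)OCC | starting material
6 | ethyl 4-[2-hydroxy-4,6-bis(methoxymethoxy)-3,5-bis(3-methylbut-2-enyl)phenyl]-2,4-dioxobutanoate (diketo ester, not isolated) | CCOC(=O)C(=O)CC(=O)c1c(O)c(CC=C(C)C)c(OCOC)c(CC=C(C)C)c1OCOC | intermediate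
7 | ethyl 5,7-bis(methoxymethoxy)-6,8-bis(3-methylbut-2-enyl)-4-oxo-4H-chromene-2-carboxylate | CCOC(=O)c1cc(=O)c2c(OCOC)c(CC=C(C)C)c(OCOC)c(CC=C(C)C)c2o1 | intermediate
8 | 2-(hydroxymethyl)-5,7-bis(methoxymethoxy)-6,8-bis(3-methylbut-2-enyl)chromen-4-one | OCc1cc(=O)c2c(OCOC)c(CC=C(C)C)c(OCOC)c(CC=C(C)C)c2o1 | intermediate
9 | 5,7-bis(methoxymethoxy)-6,8-bis(3-methylbut-2-enyl)-4-oxo-4H-chromene-2-carbaldehyde | O=Cc1cc(=O)c2c(OCOC)c(CC=C(C)C)c(OCOC)c(CC=C(C)C)c2o1 | intermediate
10 | 2-ethynyl-5,7-bis(methoxymethoxy)-6,8-bis(3-methylbut-2-enyl)chromen-4-one | C#Cc1cc(=O)c2c(OCOC)c(CC=C(C)C)c(OCOC)c(CC=C(C)C)c2o1 | intermediate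
11 | 3,4-dibromofuran | Brc1cocc1Br | starting material
12 | 3-bromo-4-lithiofuran (not isolated) | [Li]c1cocc1Br | intermediate
13 | 3-bromo-4-(3-methylbut-2-enyl)furan | Brc1cocc1CC=C(C)C | intermediate
14 | 3-methoxy-4-(3-methylbut-2-enyl)furan | COc1cocc1CC=C(C)C | intermediate
15 | 2-[5-methoxy-6-(3-methylbut-2-enyl)-7-oxabicyclo[2.2.1]hepta-2,5-dien-2-yl]-5,7-bis(methoxymethoxy)-6,8-bis(3-methylbut-2-enyl)chromen-4-one (racemic cycloadduct, not isolated) | COC1=C(CC=C(C)C)C2OC1C=C2c1cc(=O)c2c(OCOC)c(CC=C(C)C)c(OCOC)c(CC=C(C)C)c2o1 | intermediate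
16 | 2-[3-hydroxy-4-methoxy-5-(3-methylbut-2-enyl)phenyl]-5,7-bis(methoxymethoxy)-6,8-bis(3-methylbut-2-enyl)chromen-4-one | COc1c(O)cc(-c2cc(=O)c3c(OCOC)c(CC=C(C)C)c(OCOC)c(CC=C(C)C)c3o2)cc1CC=C(C)C | intermediate
17 | 2-[4-methoxy-3-(methoxymethoxy)-5-(3-methylbut-2-enyl)phenyl]-5,7-bis(methoxymethoxy)-6,8-bis(3-methylbut-2-enyl)chromen-4-one | COCOc1cc(-c2cc(=O)c3c(OCOC)c(CC=C(C)C)c(OCOC)c(CC=C(C)C)c3o2)cc(CC=C(C)C)c1OC | intermediate
18 | (2S)-2-[4-methoxy-3-(methoxymethoxy)-5-(3-methylbut-2-enyl)phenyl]-5,7-bis(methoxymethoxy)-6,8-bis(3-methylbut-2-enyl)-2,3-dihydrochromen-4-one | COCOc1cc([C@@H]2CC(=O)c3c(OCOC)c(CC=C(C)C)c(OCOC)c(CC=C(C)C)c3O2)cc(CC=C(C)C)c1OC | intermediate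
19 | isoamoritin, (2S)-5,7-dihydroxy-2-[3-hydroxy-4-methoxy-5-(3-methylbut-2-enyl)phenyl]-6,8-bis(3-methylbut-2-enyl)-2,3-dihydrochromen-4-one | COc1c(O)cc([C@@H]2CC(=O)c3c(O)c(CC=C(C)C)c(O)c(CC=C(C)C)c3O2)cc1CC=C(C)C | target

**Step count**

Total: 12 steps. Longest linear sequence: 10 steps (steps 1–6 and 9–12); the furan branch (steps 7 and 8) joins at step 9.

**Steps most likely to fail**

Step 9. The alkyne may be too weakly activated for cycloaddition at temperatures the furan tolerates. The furan may instead add as a nucleophile to the alkyne terminus and re-aromatise, or cycloreversion may outrun the bridge opening. The fallback uses known chemistry and keeps the furan benzannulation, but on a dienophile of the established acetylenic-ester class, and joins ring B to ring A afterwards. It sets out from 14 and 4. Furan 14 and methyl propiolate (toluene, 60 °C; then PPTS) should give, through the cycloadduct methyl 5-methoxy-6-(3-methylbut-2-enyl)-7-oxabicyclo[2.2.1]hepta-2,5-diene-2-carboxylate F1, the phenol methyl 3-hydroxy-4-methoxy-5-(3-methylbut-2-enyl)benzoate F2. MOM protection (MOMCl, i-Pr2NEt) gives methyl 4-methoxy-3-(methoxymethoxy)-5-(3-methylbut-2-enyl)benzoate F3. Claisen acylation of the dianion of 4 (LiN(SiMe3)2, THF) with F3, a Baker–Venkataraman-type flavone assembly, gives 1-[2-hydroxy-4,6-bis(methoxymethoxy)-3,5-bis(3-methylbut-2-enyl)phenyl]-3-[4-methoxy-3-(methoxymethoxy)-5-(3-methylbut-2-enyl)phenyl]propane-1,3-dione F4. Cyclodehydration (NaOAc, AcOH, 80 °C) returns to the route at 17.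

Step 11. Hydride transfer to the electron-rich, hindered flavone may be slow. Facial selectivity with the 2-aryl group may be poor, ring opening of the copper enolate may erode the enantiomeric purity, and the C4 ketone may be over-reduced. The fallback replaces asymmetric catalysis by racemic reduction and resolution. It sets out from 17: conjugate reduction with LiBH(s-Bu)3 (THF, −78 °C) should give racemic 2-[4-methoxy-3-(methoxymethoxy)-5-(3-methylbut-2-enyl)phenyl]-5,7-bis(methoxymethoxy)-6,8-bis(3-methylbut-2-enyl)-2,3-dihydrochromen-4-one F5. Preparative chromatography on a cellulose carbamate chiral stationary phase separates it into 18, where the route is rejoined, and the (2R)-enantiomer F6, which is set aside.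

Step 6. Methoxide may attack the electrophilic formyl-substituted pyranone and open the ring, or methanol may add in conjugate fashion to the newly formed alkyne. The fallback avoids methanolic base by a Corey–Fuchs-type sequence with a stereoselective hydrogenolysis. It sets out from 9: dibromo-olefination (CBr4, PPh3, Et3N, CH2Cl2, 0 °C) gives 2-(2,2-dibromoethenyl)-5,7-bis(methoxymethoxy)-6,8-bis(3-methylbut-2-enyl)chromen-4-one F7. Pd(PPh3)4-catalysed hydrogenolysis with Bu3SnH removes the bromine trans to the chromone and gives 2-[(Z)-2-bromoethenyl]-5,7-bis(methoxymethoxy)-6,8-bis(3-methylbut-2-enyl)chromen-4-one F8. Anti-elimination of HBr with DBU (THF, rt) returns to the route at 10.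

Further compounds
F1 | step 9 | methyl 5-methoxy-6-(3-methylbut-2-enyl)-7-oxabicyclo[2.2.1]hepta-2,5-diene-2-carboxylate (racemic) | COC(=O)C1=CC2OC1C(CC=C(C)C)=C2OC
F2 | step 9 | methyl 3-hydroxy-4-methoxy-5-(3-methylbut-2-enyl)benzoate | COC(=O)c1cc(O)c(OC)c(CC=C(C)C)c1
F3 | step 9 | methyl 4-methoxy-3-(methoxymethoxy)-5-(3-methylbut-2-enyl)benzoate | COCOc1cc(C(=O)OC)cc(CC=C(C)C)c1OC
F4 | step 9 | 1-[2-hydroxy-4,6-bis(methoxymethoxy)-3,5-bis(3-methylbut-2-enyl)phenyl]-3-[4-methoxy-3-(methoxymethoxy)-5-(3-methylbut-2-enyl)phenyl]propane-1,3-dione | COCOc1cc(C(=O)CC(=O)c2c(O)c(CC=C(C)C)c(OCOC)c(CC=C(C)C)c2OCOC)cc(CC=C(C)C)c1OC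
F5 | step 11 | racemic 2-[4-methoxy-3-(methoxymethoxy)-5-(3-methylbut-2-enyl)phenyl]-5,7-bis(methoxymethoxy)-6,8-bis(3-methylbut-2-enyl)-2,3-dihydrochromen-4-one | COCOc1cc(C2CC(=O)c3c(OCOC)c(CC=C(C)C)c(OCOC)c(CC=C(C)C)c3O2)cc(CC=C(C)C)c1OC
F6 | step 11 | (2R)-2-[4-methoxy-3-(methoxymethoxy)-5-(3-methylbut-2-enyl)phenyl]-5,7-bis(methoxymethoxy)-6,8-bis(3-methylbut-2-enyl)-2,3-dihydrochromen-4-one | COCOc1cc([C@H]2CC(=O)c3c(OCOC)c(CC=C(C)C)c(OCOC)c(CC=C(C)C)c3O2)cc(CC=C(C)C)c1OC
F7 | step 6 | 2-(2,2-dibromoethenyl)-5,7-bis(methoxymethoxy)-6,8-bis(3-methylbut-2-enyl)chromen-4-one | BrC(Br)=Cc1cc(=O)c2c(OCOC)c(CC=C(C)C)c(OCOC)c(CC=C(C)C)c2o1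
F8 | step 6 | 2-[(Z)-2-bromoethenyl]-5,7-bis(methoxymethoxy)-6,8-bis(3-methylbut-2-enyl)chromen-4-one | Br/C=C\c1cc(=O)c2c(OCOC)c(CC=C(C)C)c(OCOC)c(CC=C(C)C)c2o1
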